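**Retrosynthetic overview**
1. No ring is built: ring C of every unit is bought. (+)-Catechin 1, as its tetrabenzyl ether 2, serves as both the middle and the lower unit; (+)-dihydromyricetin 3, as benzyl ether 4 and then diol 5, serves as the upper (pyrogallol) unit.
2. First union, C4(upper)–C8(middle): Lewis acid coupling of 5 with 2 gives dimer 6.
3. Key step: oxidative C4–H to C4–O etherification at the free lower terminus of 6 turns the chain end from nucleophile into electrophile (7).
4. Second union, C4(middle)–C8(lower): 7 with 2 gives trimer 8; hydrogenolysis of thirteen benzyl ethers gives target 9.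

Assumption: (+)-catechin and (+)-dihydromyricetin (ampelopsin), both bulk plant products of the natural 2R series, count as cheap starting materials; the configuration at the temporary C4–O centres of 5 and 7 is lost on ionisation and is drawn only for definiteness.

**Route**

Step 1
Reactants: 1 (+)-catechin
Product: 2 5,7,3',4'-tetra-O-benzyl-(+)-catechin
Conditions: BnBr (4.4 equiv), K2CO3, DMF, 0 °C to rt, argon
Reagents that add atoms: benzyl bromide, BrCc1ccccc1
Why: Williamson ether synthesis, in which carbonate deprotonates only the four phenols, so the secondary 3-OH stays free and no stereocentre is touched.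

Step 2
Reactants: 3 (+)-dihydromyricetin
Product: 4 5,7,3',4',5'-penta-O-benzyl-(+)-dihydromyricetin
Conditions: BnBr (6 equiv), K2CO3, n-Bu4NI (cat.), DMF, rt, argon
Reagents that add atoms: benzyl bromide, BrCc1ccccc1
Why: Williamson ether synthesis on all five phenols (the hydrogen-bonded 5-OH reacts last), with the weak base leaving the 3-OH and the C2/C3 centres of the 2,3-trans flavanonol untouched.

Step 3
Reactants: 4 5,7,3',4',5'-penta-O-benzyl-(+)-dihydromyricetin
Product: 5 (2R,3S,4R)-5,7-bis(benzyloxy)-2-[3,4,5-tris(benzyloxy)phenyl]chromane-3,4-diol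
Conditions: NaBH4, THF–EtOH (1:1), 0 °C to rt
Reagents that add atoms: none
Why: Borohydride reduction of the aryl ketone, where axial hydride delivery gives mainly the equatorial 4α-alcohol (3,4-trans), a centre that is ionised again in step 4.

Step 4
Reactants: 5 penta-O-benzyl flavan-3,4-diol; 2 tetra-O-benzyl-(+)-catechin (4 equiv, excess recovered)
Product: 6 nona-O-benzyl-gallocatechin-(4α→8)-catechin
Conditions: TiCl4 (1.1 equiv), CH2Cl2–THF (9:1), 0 °C to rt; H2O quench
Reagents that add atoms: none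
Why: Friedel–Crafts alkylation by SN1 ionisation of the C4 hydroxyl, in which the most nucleophilic position of 2 (C8 of ring A) adds anti to the 3-hydroxyl, so the new C4 centre is 4α (3,4-trans), and excess 2 suppresses self-condensation.

Step 5
Reactants: 6 nona-O-benzyl-gallocatechin-(4α→8)-catechin
Product: 7 nona-O-benzyl-gallocatechin-(4α→8)-[4β-(2-ethoxyethoxy)catechin]
Conditions: DDQ (1.5 equiv), 2-ethoxyethanol (10 equiv), CH2Cl2, rt
Reagents that add atoms: 2-ethoxyethanol, CCOCCO
Why: Proposed new method: site-selective oxidative C–H etherification of a 4→8-linked dimer at the C4 methylene of its lower unit, in which DDQ forms a charge-transfer complex with the electron-rich ring A of that unit and abstracts the pseudo-axial C4 hydride to give a cation stabilised by the 5-, 7- and ring oxygen atoms, 2-ethoxyethanol then adds axially, trans to the C2 aryl group, to form the C4–O bond (4β), while the doubly benzylic interflavan C4–H of the upper unit is spared because it is shielded by the ortho substituents of the attached ring and its cation cannot become planar without the C8-linked aryl group clashing with the peri 5-benzyloxy group; the closest known reaction type is the DDQ/alcohol benzylic oxidative etherification at C4 of benzylated catechin and epicatechin monomers.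

Step 6
Reactants: 7 4β-(2-ethoxyethoxy) dimer; 2 tetra-O-benzyl-(+)-catechin (4 equiv, excess recovered)
Product: 8 trideca-O-benzyl-gallocatechin-(4α→8)-catechin-(4α→8)-catechin
Conditions: TiCl4 (1.1 equiv), CH2Cl2–THF (9:1), 0 °C to rt; H2O quench
Reagents that add atoms: none
Why: Friedel–Crafts alkylation by SN1 ionisation of the chelating 4-alkoxy group, in which C8 of 2 adds anti to the 3-hydroxyl of the middle unit to set its C4 centre as 4α (3,4-trans), as in step 4.

Step 7
Reactants: 8 trideca-O-benzyl trimer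
Product: 9 gallocatechin-(4α→8)-catechin-(4α→8)-catechin
Conditions: H2 (1 atm), Pd(OH)2/C, THF–MeOH–H2O (20:1:1), rt; filtration under argon, Sephadex LH-20, freeze-drying
Reagents that add atoms: none
Why: Catalytic hydrogenolysis of thirteen benzyl aryl ethers under neutral conditions, which leaves the acid-labile interflavan bonds and all eight stereocentres untouched.

**Compound list**

1 | (+)-catechin, (2R,3S)-2-(3,4-dihydroxyphenyl)chromane-3,5,7-triol | Oc1cc(O)c2c(c1)O[C@H](c1ccc(O)c(O)c1)[C@@H](O)C2 | starting material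

2 | 5,7,3',4'-tetra-O-benzyl-(+)-catechin, (2R,3S)-5,7-bis(benzyloxy)-2-[3,4-bis(benzyloxy)phenyl]chroman-3-ol | c1ccccc1COc1cc(OCc3ccccc3)c2c(c1)O[C@H](c1ccc(OCc3ccccc3)c(OCc3ccccc3)c1)[C@@H](O)C2 | intermediate

3 | (+)-dihydromyricetin (ampelopsin), (2R,3R)-3,5,7-trihydroxy-2-(3,4,5-trihydroxyphenyl)chroman-4-one | Oc1cc(O)c2c(c1)O[C@H](c1cc(O)c(O)c(O)c1)[C@@H](O)C2=O | starting material

4 | 5,7,3',4',5'-penta-O-benzyl-(+)-dihydromyricetin, (2R,3R)-5,7-bis(benzyloxy)-3-hydroxy-2-[3,4,5-tris(benzyloxy)phenyl]chroman-4-one | c1ccccc1COc1cc(OCc3ccccc3)c2c(c1)O[C@H](c1cc(OCc3ccccc3)c(OCc3ccccc3)c(OCc3ccccc3)c1)[C@@H](O)C2=O | intermediate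

5 | (2R,3S,4R)-5,7-bis(benzyloxy)-2-[3,4,5-tris(benzyloxy)phenyl]chromane-3,4-diol (2,3-trans-3,4-trans; 4-OH α) | c1ccccc1COc1cc(OCc3ccccc3)c2c(c1)O[C@H](c1cc(OCc3ccccc3)c(OCc3ccccc3)c(OCc3ccccc3)c1)[C@@H](O)[C@@H]2O | intermediate

6 | nona-O-benzyl-gallocatechin-(4α→8)-catechin (both units 2R,3S; interflavan bond trans to the upper 3-OH; all nine phenols benzylated, both 3-OH free) | c1ccccc1COc1cc(OCc3ccccc3)c2c(c1)O[C@H](c1cc(OCc3ccccc3)c(OCc3ccccc3)c(OCc3ccccc3)c1)[C@@H](O)[C@@H]2c1c(OCc3ccccc3)cc(OCc3ccccc3)c2c1O[C@H](c1ccc(OCc3ccccc3)c(OCc3ccccc3)c1)[C@@H](O)C2 | intermediate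

7 | nona-O-benzyl-gallocatechin-(4α→8)-[4β-(2-ethoxyethoxy)catechin] (6 with a 2-ethoxyethoxy group at C4 of the lower unit, cis to its 3-OH and trans to its C2 aryl group) | c1ccccc1COc1cc(OCc3ccccc3)c2c(c1)O[C@H](c1cc(OCc3ccccc3)c(OCc3ccccc3)c(OCc3ccccc3)c1)[C@@H](O)[C@@H]2c1c(OCc3ccccc3)cc(OCc3ccccc3)c2c1O[C@H](c1ccc(OCc3ccccc3)c(OCc3ccccc3)c1)[C@@H](O)[C@H]2OCCOCC | intermediate

8 | trideca-O-benzyl-gallocatechin-(4α→8)-catechin-(4α→8)-catechin (all units 2R,3S; both interflavan bonds 3,4-trans; three 3-OH free) | c1ccccc1COc1cc(OCc3ccccc3)c2c(c1)O[C@H](c1cc(OCc3ccccc3)c(OCc3ccccc3)c(OCc3ccccc3)c1)[C@@H](O)[C@@H]2c1c(OCc3ccccc3)cc(OCc3ccccc3)c2c1O[C@H](c1ccc(OCc3ccccc3)c(OCc3ccccc3)c1)[C@@H](O)[C@@H]2c1c(OCc3ccccc3)cc(OCc3ccccc3)c2c1O[C@H](c1ccc(OCc3ccccc3)c(OCc3ccccc3)c1)[C@@H](O)C2 | intermediate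

9 | gallocatechin-(4α→8)-catechin-(4α→8)-catechin (CNP0155646.1; all units 2R,3S, both interflavan bonds 3,4-trans) | Oc1cc(O)c2c(c1)O[C@H](c1cc(O)c(O)c(O)c1)[C@@H](O)[C@@H]2c1c(O)cc(O)c2c1O[C@H](c1ccc(O)c(O)c1)[C@@H](O)[C@@H]2c1c(O)cc(O)c2c1O[C@H](c1ccc(O)c(O)c1)[C@@H](O)C2 | target

**Step count**

Total steps: 7. Longest linear sequence: 6 (steps 2 to 7, from 3).

**Three steps most likely to fail**

Step 5 (the proposed new step). The risks are hydride abstraction at the interflavan methine of the upper unit and over-oxidation of the product to the 4-ketone. The fallback uses known chemistry and reverses the order of assembly, so that the oxidation is done on the monomer. It sets out from 2: DDQ and 2-ethoxyethanol in CH2Cl2 at rt give 4β-(2-ethoxyethoxy)-5,7,3',4'-tetra-O-benzylcatechin F1. F1 with 2 (4 equiv) and TiCl4 in CH2Cl2–THF at 0 °C gives octa-O-benzyl-catechin-(4α→8)-catechin F2. F2 (1.5 equiv, with C8 of its upper unit as the nucleophile) is then coupled with diol 5 under TiCl4 as in step 4. The fallback comes back to the route at 8 and bypasses 6 and 7.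

Step 2. The risks are incomplete benzylation of the hydrogen-bonded 5-OH and base- or air-induced damage to the pyrogallol ring and the flavanonol (epimerisation, dehydrogenation). The fallback forms the first interflavan bond before any protection. It sets out from 3: NaBH4 in EtOH gives leucodelphinidin F3, which is not isolated but added to an aqueous solution of 1 (3 equiv) at pH 5 (AcOH) under nitrogen. Sephadex LH-20 chromatography then gives gallocatechin-(4α→8)-catechin F4. BnBr, K2CO3 and DMF benzylate the nine phenols of F4, and the fallback comes back to the route at 6, bypassing 4 and 5.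

Step 6. The risks are an incomplete 3,4-trans preference with the free 3-OH next to the ionising centre and self-condensation of the dimeric electrophile. The fallback replaces simple Lewis acid ionisation by neighbouring-group participation. It sets out from 7: Ac2O, pyridine and DMAP give the 3,3''-di-O-acetate of 7 F5. F5 with 2 (4 equiv) and TMSOTf (cat.) in CH2Cl2 at −78 °C reacts through a cis-fused acyloxonium ion on the β face of the middle unit, which forces attack from the α face and gives the trimer 3,3''-di-O-acetate F6. NaOMe (cat.) in MeOH–THF removes both acetates, and the fallback comes back to the route at 8.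

**Further compounds**

F1 | step 5 | (2R,3S,4S)-5,7-bis(benzyloxy)-2-[3,4-bis(benzyloxy)phenyl]-4-(2-ethoxyethoxy)chroman-3-ol (4β ether of 2) | c1ccccc1COc1cc(OCc3ccccc3)c2c(c1)O[C@H](c1ccc(OCc3ccccc3)c(OCc3ccccc3)c1)[C@@H](O)[C@H]2OCCOCC

F2 | step 5 | octa-O-benzyl-catechin-(4α→8)-catechin (perbenzylated procyanidin B3, both 3-OH free) | c1ccccc1COc1cc(OCc3ccccc3)c2c(c1)O[C@H](c1ccc(OCc3ccccc3)c(OCc3ccccc3)c1)[C@@H](O)[C@@H]2c1c(OCc3ccccc3)cc(OCc3ccccc3)c2c1O[C@H](c1ccc(OCc3ccccc3)c(OCc3ccccc3)c1)[C@@H](O)C2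

F3 | step 2 | leucodelphinidin, (2R,3S,4R)-2-(3,4,5-trihydroxyphenyl)chromane-3,4,5,7-tetrol | Oc1cc(O)c2c(c1)O[C@H](c1cc(O)c(O)c(O)c1)[C@@H](O)[C@@H]2O

F4 | step 2 | gallocatechin-(4α→8)-catechin (prodelphinidin B3) | Oc1cc(O)c2c(c1)O[C@H](c1cc(O)c(O)c(O)c1)[C@@H](O)[C@@H]2c1c(O)cc(O)c2c1O[C@H](c1ccc(O)c(O)c1)[C@@H](O)C2

F5 | step 6 | 3,3''-di-O-acetyl-nona-O-benzyl-gallocatechin-(4α→8)-[4β-(2-ethoxyethoxy)catechin] | c1ccccc1COc1cc(OCc3ccccc3)c2c(c1)O[C@H](c1cc(OCc3ccccc3)c(OCc3ccccc3)c(OCc3ccccc3)c1)[C@@H](OC(C)=O)[C@@H]2c1c(OCc3ccccc3)cc(OCc3ccccc3)c2c1O[C@H](c1ccc(OCc3ccccc3)c(OCc3ccccc3)c1)[C@@H](OC(C)=O)[C@H]2OCCOCC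

F6 | step 6 | trideca-O-benzyl-gallocatechin-(4α→8)-catechin-(4α→8)-catechin 3,3''-di-O-acetate (upper and middle 3-OH acetylated, lower 3-OH free) | c1ccccc1COc1cc(OCc3ccccc3)c2c(c1)O[C@H](c1cc(OCc3ccccc3)c(OCc3ccccc3)c(OCc3ccccc3)c1)[C@@H](OC(C)=O)[C@@H]2c1c(OCc3ccccc3)cc(OCc3ccccc3)c2c1O[C@H](c1ccc(OCc3ccccc3)c(OCc3ccccc3)c1)[C@@H](OC(C)=O)[C@@H]2c1c(OCc3ccccc3)cc(OCc3ccccc3)c2c1O[C@H](c1ccc(OCc3ccccc3)c(OCc3ccccc3)c1)[C@@H](O)C2
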